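**Strategy**

Everything rests on making the C8–C9 single bond last. A silver-assisted Mizoroki–Heck alkenylation joins the unprotected (5R,6S)-6-vinyl cis-diol of ring A to an all-E C29 polyenyl iodide that already carries the (5′R,8′S) furanoid bicycle; in one operation it forms C8–C9, sets the E-C7=C8 double bond and completes the C40 skeleton. The step exploits the fully substituted carbinol C6, flanked by quaternary C1 and C5 in ring A: palladium on C7 finds β-hydrogens only on C8. Both end groups come from one Sharpless epoxide of β-cyclogeraniol: retentive palladium/CO2 opening gives the cis-diol, and SN2′ reduction followed by gold-catalysed allene cyclisation gives the furanoid ring.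

Key step: step 16

Remark: positions are given in carotenoid numbering (ring A = C1–C6 with the diol, primed numbers = furanoid end); the allene axis of 13 is written on its central carbon in SMILES; 1, 9 and 19 are taken as purchasable.

**Route**

Step 1
Reactants: 1 β-cyclocitral
Product: 2 β-cyclogeraniol
Conditions: NaBH4, MeOH, 0 °C
Reagents that add atoms: none
Why: Borohydride 1,2-reduction of the hindered enal should give the allylic alcohol needed for the Sharpless epoxidation; no stereocentre is formed.

Step 2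
Reactants: 2 β-cyclogeraniol
Product: 3 [(1R,6R)-2,2,6-trimethyl-7-oxabicyclo[4.1.0]heptan-1-yl]methanol
Conditions: Ti(Oi-Pr)4 (10 mol %), D-(−)-diethyl tartrate (12 mol %), t-BuOOH, 4 Å molecular sieves, CH2Cl2, −20 °C
Reagents that add atoms: tert-butyl hydroperoxide CC(C)(C)OO
Why: Sharpless asymmetric epoxidation of the tetrasubstituted allylic alcohol; the D-(−)-tartrate titanium complex should deliver oxygen to the face of C5=C6 that makes C5 R (the mirror image of the geraniol/L-(+)-tartrate case), and since both C–O bonds form on one face C6 is set at the same time.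

Step 3
Reactants: 3 epoxy alcohol
Product: 4 (1S,6R)-2,2,6-trimethyl-7-oxabicyclo[4.1.0]heptane-1-carbaldehyde
Conditions: Dess–Martin periodinane, pyridine, CH2Cl2, 0 °C to rt
Reagents that add atoms: none
Why: Buffered Dess–Martin oxidation of the neopentyl-type primary alcohol should leave the acid-sensitive oxirane intact; the aldehyde has no α-hydrogen, so neither stereocentre can epimerise.

Step 4
Reactants: 4 epoxy aldehyde
Product: 5 (1S,6R)-1-ethenyl-2,2,6-trimethyl-7-oxabicyclo[4.1.0]heptane
Conditions: Ph3PCH3Br, KOt-Bu, THF, 0 °C to rt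
Reagents that add atoms: methyltriphenylphosphonium bromide C[P+](c1ccccc1)(c1ccccc1)c1ccccc1.[Br-]
Why: Wittig methylenation with the unhindered, non-stabilised ylide should convert even this crowded aldehyde into the vinyl group (C7=C8) without touching the oxirane.

Step 5
Reactants: 5 vinyl epoxide
Product: 6 (3aR,7aS)-7a-ethenyl-3a,7,7-trimethylhexahydro-1,3-benzodioxol-2-one
Conditions: Pd2(dba)3·CHCl3 (2.5 mol %), P(Oi-Pr)3 (15 mol %), CO2 (1 atm), THF, 0 °C to rt
Reagents that add atoms: carbon dioxide O=C=O
Why: Palladium-catalysed CO2 insertion into a vinyl epoxide: zerovalent palladium ionises C6–O with inversion to a π-allyl complex, the C5 alkoxide picks up CO2 and the tethered carbonate closes on C6 anti to palladium, so the double inversion should return C6–O to the face of C5–O (cis-fused carbonate, net retention), while the absence of any hydrogen next to C6 rules out β-hydride loss from the π-allyl complex.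

Step 6
Reactants: 6 cyclic carbonate
Product: 7 (1S,2R)-1-ethenyl-2,6,6-trimethylcyclohexane-1,2-diol
Conditions: NaOH, MeOH–H2O, 50 °C
Reagents that add atoms: none
Why: Saponification cleaves only the carbonyl–oxygen bonds, so both carbinol configurations should be retained and the free cis-diol released.

Step 7
Reactants: 4 epoxy aldehyde
Product: 8 (1R,6R)-1-ethynyl-2,2,6-trimethyl-7-oxabicyclo[4.1.0]heptane
Conditions: dimethyl (1-diazo-2-oxopropyl)phosphonate, K2CO3, MeOH, 0 °C to rt
Reagents that add atoms: dimethyl (1-diazo-2-oxopropyl)phosphonate COP(=O)(OC)C(=[N+]=[N-])C(C)=O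
Why: Seyferth–Gilbert homologation with the Ohira–Bestmann reagent should turn the non-enolisable aldehyde into the terminal alkyne (C7≡C8) under mild base that leaves the tetrasubstituted oxirane alone.

Step 8
Reactants: 9 but-2-yn-1-ol
Product: 11 (2E)-3-iodobut-2-en-1-ol, via alkenylzirconocene 10 (not isolated)
Conditions: Cp2Zr(H)Cl (2.2 equiv), THF, rt; then I2, 0 °C
Reagents that add atoms: iodine II
Why: Hydrozirconation–iodination: after the hydroxyl is capped as its zirconium alkoxide, syn addition of Zr–H should place zirconium on C3, away from the bulky CH2O–Zr group (equilibration by the excess hydride reinforces this), and iodinolysis with retention gives the E iodide.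

Step 9
Reactants: 8 ethynyl epoxide and 11 (2E)-3-iodobut-2-en-1-ol
Product: 12 (2E)-3-methyl-5-[(1R,6R)-2,2,6-trimethyl-7-oxabicyclo[4.1.0]heptan-1-yl]pent-2-en-4-yn-1-ol
Conditions: PdCl2(PPh3)2 (3 mol %), CuI (6 mol %), i-Pr2NH, THF, rt
Reagents that add atoms: none
Why: Sonogashira coupling forms C8′–C9′ with retention of the E iodide geometry; oxidative addition to the alkenyl iodide should be much faster than any ionisation of the hindered propargylic oxirane.

Step 10
Reactants: 12 epoxy enynol
Product: 13 (2E)-5-[(2R)-2-hydroxy-2,6,6-trimethylcyclohexylidene]-3-methylpenta-2,4-dien-1-ol with (R) allene axis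
Conditions: i-Bu2AlH (4 equiv), CH2Cl2, −20 to 0 °C; aqueous KNaC4H4O6 work-up
Reagents that add atoms: none
Why: SN2′ reduction of the propargylic oxirane: aluminium bound to the oxirane oxygen should deliver hydride to C8′ on the oxygen face while C6′–O breaks, the course known for 5,6-epoxy-7-yne end groups of this type, so the C6′ centre is traded for the (R) allene axis and C5′ (R) is untouched.

Step 11
Reactants: 13 allenic diol
Product: 14 (2E)-3-[(2S,7aR)-4,4,7a-trimethyl-2,4,5,6,7,7a-hexahydro-1-benzofuran-2-yl]but-2-en-1-ol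
Conditions: AuCl3 (5 mol %), THF, rt, dark
Reagents that add atoms: none
Why: Gold-catalysed 5-endo cycloisomerisation of the α-hydroxyallene: O5′ adds to C8′ of the activated C7′=C8′ bond within the plane of the new ring, so the allene axis should be transferred completely to C8′ (R axis plus 5′R gives 8′S, side chain cis to the C5′ methyl group), protodeauration leaves C6′=C7′, and the E geometry of C9′=C10′ keeps the primary hydroxyl out of reach.

Step 12
Reactants: 14 furanoid alcohol
Product: 16 tributyl{(2E)-3-[(2S,7aR)-4,4,7a-trimethyl-2,4,5,6,7,7a-hexahydro-1-benzofuran-2-yl]but-2-en-1-yl}phosphonium bromide, via allylic bromide 15 (not isolated)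
Conditions: CBr4 (1.05 equiv), PBu3 (2.1 equiv), 2,6-lutidine (0.2 equiv), CH2Cl2, −20 °C to rt
Reagents that add atoms: carbon tetrabromide BrC(Br)(Br)Br; tributylphosphine CCCCP(CCCC)CCCC
Why: Appel bromination of the primary allylic alcohol followed by SN2 quaternisation with the second equivalent of phosphine runs under essentially neutral conditions, which should spare the acid-labile doubly allylic C8′–O bond.

Step 13
Reactants: 11 (2E)-3-iodobut-2-en-1-ol
Product: 18 tributyl[(2E)-3-iodobut-2-en-1-yl]phosphonium bromide, via allylic bromide 17 (not isolated)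
Conditions: CBr4 (1.05 equiv), PBu3 (2.1 equiv), CH2Cl2, −20 °C to rt
Reagents that add atoms: carbon tetrabromide BrC(Br)(Br)Br; tributylphosphine CCCCP(CCCC)CCCC
Why: Appel bromination and in-situ SN2 quaternisation at the primary allylic carbon; the alkenyl iodide is inert to phosphine without a metal catalyst.

Step 14
Reactants: 18 iodobutenylphosphonium bromide and 19 (2E,4E,6E)-2,7-dimethylocta-2,4,6-trienedial
Product: 21 (2E,4E,6E,8E,10E)-11-iodo-2,7-dimethyldodeca-2,4,6,8,10-pentaenal, via phosphonium ylide 20 (not isolated)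
Conditions: KOt-Bu, THF, −78 °C; then added to 19 (3 equiv), −78 to 0 °C, dark
Reagents that add atoms: none
Why: Wittig olefination forming C11=C12; allylic trialkylphosphonium ylides are E-selective with aldehydes, and the excess of the symmetric dialdehyde should hold the reaction at mono-olefination.

Step 15
Reactants: 16 furanoid phosphonium bromide and 21 iodopentaenal
Product: 23 (2S,7aR)-2-[(2E,4E,6E,8E,10E,12E,14E)-15-iodo-6,11-dimethylhexadeca-2,4,6,8,10,12,14-heptaen-2-yl]-4,4,7a-trimethyl-2,4,5,6,7,7a-hexahydro-1-benzofuran, via phosphonium ylide 22 (not isolated)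
Conditions: KOt-Bu, THF, −78 °C; then 21, −78 to 0 °C, dark
Reagents that add atoms: none
Why: E-selective Wittig olefination of the trialkylphosphonium ylide forms C11′=C12′; at −78 °C the ylide should be trapped by the aldehyde before any E1cB opening of the C8′–O bond, so C8′ keeps its configuration.

Step 16
Reactants: 23 C29 polyenyl iodide and 7 vinyl cis-diol
Product: 24 (5R,6S,5′R,8′S)-5′,8′-epoxy-5,6,5′,8′-tetrahydro-β,β-carotene-5,6-diol (target)
Conditions: Pd(OAc)2 (10 mol %), Ag2CO3 (1.5 equiv), 7 (3 equiv), DMF, 25–40 °C, argon, dark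
Reagents that add atoms: none
Why: Zerovalent palladium adds oxidatively to the C9–I bond of 23 with retention of the E geometry, silver removes iodide, the terminal alkene of 7 inserts syn with C9 bonding to C8 and palladium to C7, and syn β-hydride elimination from C8 followed by base-assisted catalyst regeneration releases the diene. The closest known reaction type is the Mizoroki–Heck alkenylation of tertiary vinyl carbinols with alkenyl iodides under silver-assisted, near-room-temperature conditions, which gives conjugated dienols. No ring is closed and no stereocentre is formed; the new C7=C8 bond should be E because the syn elimination runs through the rotamer that keeps ring A and the polyene apart, and C5, C6, C5′ and C8′ are not touched. The step needs insertion at C8, one direction of elimination and chemoselectivity for the terminal alkene: C6 is a fully substituted carbinol between quaternary C1 and C5, so palladium on C7 finds β-hydrogens only on C8 (no ketone formation, no chain walking), the monosubstituted vinyl group inserts far faster than the internal polyene double bonds, and 7 is used in excess. The free cis-diol and the furanoid ether should tolerate the weakly basic medium, so nothing has to be deprotected afterwards.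

**Compound list**

1 | β-cyclocitral (2,6,6-trimethylcyclohex-1-ene-1-carbaldehyde) | CC1=C(C=O)C(C)(C)CCC1 | starting material
2 | β-cyclogeraniol ((2,6,6-trimethylcyclohex-1-en-1-yl)methanol) | CC1=C(CO)C(C)(C)CCC1 | intermediate
3 | [(1R,6R)-2,2,6-trimethyl-7-oxabicyclo[4.1.0]heptan-1-yl]methanol | OC[C@@]12O[C@]1(C)CCCC2(C)C | intermediate
4 | (1S,6R)-2,2,6-trimethyl-7-oxabicyclo[4.1.0]heptane-1-carbaldehyde | O=C[C@@]12O[C@]1(C)CCCC2(C)C | intermediate
5 | (1S,6R)-1-ethenyl-2,2,6-trimethyl-7-oxabicyclo[4.1.0]heptane | C=C[C@@]12O[C@]1(C)CCCC2(C)C | intermediate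
6 | (3aR,7aS)-7a-ethenyl-3a,7,7-trimethylhexahydro-1,3-benzodioxol-2-one | C=C[C@@]12OC(=O)O[C@]1(C)CCCC2(C)C | intermediate
7 | (1S,2R)-1-ethenyl-2,6,6-trimethylcyclohexane-1,2-diol | C=C[C@]1(O)C(C)(C)CCC[C@@]1(C)O | intermediate
8 | (1R,6R)-1-ethynyl-2,2,6-trimethyl-7-oxabicyclo[4.1.0]heptane | C#C[C@@]12O[C@]1(C)CCCC2(C)C | intermediate
9 | but-2-yn-1-ol | CC#CCO | starting material
10 | (E)-alkenylzirconocene chloride of but-2-yn-1-ol, zirconium on C3 and on oxygen | C/C(=C\CO[Zr](Cl)(C1C=CC=C1)C1C=CC=C1)[Zr](Cl)(C1C=CC=C1)C1C=CC=C1 | intermediate (not isolated)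
11 | (2E)-3-iodobut-2-en-1-ol | OC/C=C(C)/I | intermediate
12 | (2E)-3-methyl-5-[(1R,6R)-2,2,6-trimethyl-7-oxabicyclo[4.1.0]heptan-1-yl]pent-2-en-4-yn-1-ol | OC/C=C(\C)C#C[C@@]12O[C@]1(C)CCCC2(C)C | intermediate
13 | (2E)-5-[(2R)-2-hydroxy-2,6,6-trimethylcyclohexylidene]-3-methylpenta-2,4-dien-1-ol, (R) allene axis (5′R,6′R) | C[C@@]1(O)CCCC(C)(C)C1=[C@@]=C([H])/C(C)=C/CO | intermediate
14 | (2E)-3-[(2S,7aR)-4,4,7a-trimethyl-2,4,5,6,7,7a-hexahydro-1-benzofuran-2-yl]but-2-en-1-ol | OC/C=C(\C)[C@@H]1C=C2C(C)(C)CCC[C@@]2(C)O1 | intermediate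
15 | (2S,7aR)-2-[(2E)-4-bromobut-2-en-2-yl]-4,4,7a-trimethyl-2,4,5,6,7,7a-hexahydro-1-benzofuran | BrC/C=C(\C)[C@@H]1C=C2C(C)(C)CCC[C@@]2(C)O1 | intermediate (not isolated)
16 | tributyl{(2E)-3-[(2S,7aR)-4,4,7a-trimethyl-2,4,5,6,7,7a-hexahydro-1-benzofuran-2-yl]but-2-en-1-yl}phosphonium bromide | CCCC[P+](CCCC)(CCCC)C/C=C(\C)[C@@H]1C=C2C(C)(C)CCC[C@@]2(C)O1.[Br-] | intermediate
17 | (2E)-1-bromo-3-iodobut-2-ene | BrC/C=C(C)/I | intermediate (not isolated)
18 | tributyl[(2E)-3-iodobut-2-en-1-yl]phosphonium bromide | CCCC[P+](CCCC)(CCCC)C/C=C(C)/I.[Br-] | intermediate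
19 | (2E,4E,6E)-2,7-dimethylocta-2,4,6-trienedial | O=C/C(C)=C/C=C/C=C(C)/C=O | starting material
20 | ylide of 18, tributyl[(2E)-3-iodobut-2-en-1-ylidene]phosphorane | CCCC[P+](CCCC)(CCCC)[CH-]/C=C(C)/I | intermediate (not isolated)
21 | (2E,4E,6E,8E,10E)-11-iodo-2,7-dimethyldodeca-2,4,6,8,10-pentaenal | CC(/C=C/C=C(C)/I)=C\C=C\C=C(C)\C=O | intermediate
22 | ylide of 16 | CCCC[P+](CCCC)(CCCC)[CH-]/C=C(\C)[C@@H]1C=C2C(C)(C)CCC[C@@]2(C)O1 | intermediate (not isolated)
23 | (2S,7aR)-2-[(2E,4E,6E,8E,10E,12E,14E)-15-iodo-6,11-dimethylhexadeca-2,4,6,8,10,12,14-heptaen-2-yl]-4,4,7a-trimethyl-2,4,5,6,7,7a-hexahydro-1-benzofuran | CC(/C=C/C=C(C)/I)=C\C=C\C=C(C)\C=C\C=C(/C)[C@@H]1C=C2C(C)(C)CCC[C@@]2(C)O1 | intermediate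
24 | (5R,6S,5′R,8′S)-5′,8′-epoxy-5,6,5′,8′-tetrahydro-β,β-carotene-5,6-diol | CC(/C=C/C=C(C)/C=C/[C@]1(O)C(C)(C)CCC[C@@]1(C)O)=C\C=C\C=C(C)\C=C\C=C(/C)[C@@H]1C=C2C(C)(C)CCC[C@@]2(C)O1 | target

**Count and risks**

Total step count: 16. Longest linear sequence: 10 steps (1, 2, 3, 7, 9, 10, 11, 12, 15, 16).

Step 16 (Heck union). Insertion into the crowded vinyl group may be slow, so that the polyenylpalladium intermediate decays by homocoupling, reduction or E/Z scrambling before it couples. The fallback sets out from 7: ruthenium-catalysed cross-metathesis with vinylboronic acid pinacol ester (second-generation Hoveyda–Grubbs catalyst, CH2Cl2, 40 °C) would give the alkenylboronate (1S,2R)-2,6,6-trimethyl-1-[(E)-2-(4,4,5,5-tetramethyl-1,3,2-dioxaborolan-2-yl)ethenyl]cyclohexane-1,2-diol F1. Suzuki–Miyaura coupling of F1 with 23 (Pd(PPh3)4, aqueous K3PO4, THF, rt, dark) would then form the same C8–C9 bond and return to the route at 24.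

Step 5 (retentive carbonate formation). Ionisation of the tetrasubstituted oxirane by zerovalent palladium may be sluggish, or the alkoxide may close on the terminal carbon C8 faster than it is carboxylated. The fallback sets out from 5: an aluminium amide base (lithium 2,2,6,6-tetramethylpiperidide with Et2AlCl, toluene, 0 °C) would isomerise the oxirane by removing a proton from the C5 methyl group, giving (1S)-1-ethenyl-2,2-dimethyl-6-methylidenecyclohexan-1-ol F2 with the C6–O bond untouched. Hydroxyl-directed epoxidation (VO(acac)2, t-BuOOH, CH2Cl2) of the more electron-rich 1,1-disubstituted double bond on the face of the C6 hydroxyl would give (3S,4S)-4-ethenyl-5,5-dimethyl-1-oxaspiro[2.5]octan-4-ol F3. LiAlH4 (THF, 0 °C) would open the spiro-oxirane at its CH2 group and return to the route at 7.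

Step 11 (allene to furanoid ring). Reversible ionisation of the doubly allylic C8′–O bond of the product under the Lewis acid may erode the C8′ configuration, or the vinylallene may undergo carbocyclisation instead of O-cyclisation. The fallback sets out from 4: Horner–Wadsworth–Emmons reaction with ethyl (2E)-4-(diethoxyphosphoryl)-3-methylbut-2-enoate (NaH, THF, 0 °C) would give ethyl (2E,4E)-3-methyl-5-[(1S,6R)-2,2,6-trimethyl-7-oxabicyclo[4.1.0]heptan-1-yl]penta-2,4-dienoate F4. Reduction with i-Bu2AlH (CH2Cl2, −78 °C) would give (2E,4E)-3-methyl-5-[(1S,6R)-2,2,6-trimethyl-7-oxabicyclo[4.1.0]heptan-1-yl]penta-2,4-dien-1-ol F5. A trace of acid (pyridinium p-toluenesulfonate, CH2Cl2, 0 °C) would then trigger the classical 5,6-epoxide to 5,8-furanoid rearrangement. This gives 14 together with its C8′ epimer (2E)-3-[(2R,7aR)-4,4,7a-trimethyl-2,4,5,6,7,7a-hexahydro-1-benzofuran-2-yl]but-2-en-1-ol F6, which would have to be removed by chromatography; the fallback returns to the route at 14.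

**Further compounds**

F1 | step 16 | (1S,2R)-2,6,6-trimethyl-1-[(E)-2-(4,4,5,5-tetramethyl-1,3,2-dioxaborolan-2-yl)ethenyl]cyclohexane-1,2-diol | CC1(C)OB(/C=C/[C@]2(O)C(C)(C)CCC[C@@]2(C)O)OC1(C)C
F2 | step 5 | (1S)-1-ethenyl-2,2-dimethyl-6-methylidenecyclohexan-1-ol | C=C[C@]1(O)C(C)(C)CCCC1=C
F3 | step 5 | (3S,4S)-4-ethenyl-5,5-dimethyl-1-oxaspiro[2.5]octan-4-ol | C=C[C@]1(O)C(C)(C)CCC[C@]12CO2
F4 | step 11 | ethyl (2E,4E)-3-methyl-5-[(1S,6R)-2,2,6-trimethyl-7-oxabicyclo[4.1.0]heptan-1-yl]penta-2,4-dienoate | CCOC(=O)/C=C(C)/C=C/[C@@]12O[C@]1(C)CCCC2(C)C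
F5 | step 11 | (2E,4E)-3-methyl-5-[(1S,6R)-2,2,6-trimethyl-7-oxabicyclo[4.1.0]heptan-1-yl]penta-2,4-dien-1-ol | OC/C=C(C)/C=C/[C@@]12O[C@]1(C)CCCC2(C)C
F6 | step 11 | (2E)-3-[(2R,7aR)-4,4,7a-trimethyl-2,4,5,6,7,7a-hexahydro-1-benzofuran-2-yl]but-2-en-1-ol | OC/C=C(\C)[C@H]1C=C2C(C)(C)CCC[C@@]2(C)O1
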